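**Plan**

1. Retrosynthetic cuts: (a) the ring C=C that carries CH2OH, by an intramolecular Still–Gennari olefination, with CH2OH coming from the ester; (b) the exocyclic C(sp3)–C(sp2) bond between the ring CH stereocentre and the side-chain C(CH3)=, by a Zweifel olefination of a secondary boronic ester; (c) that C–B bond, by enantioselective conjugate borylation of an enoate.
2. Forward order: nerylacetone → terminal alkyne → carboalumination/oxirane → chloride → terminal-alkene cleavage → HWE enoate → β-boryl ester; the C8 (Z)-alkenyl iodide is made from but-2-yn-1-ol; the two are joined, then the chain is closed to the 14-membered ring last and the ester is reduced.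
3. Enabling feature: the only stereocentre is a ring CH of the 14-membered carbocycle that is bonded to the sp2 carbon C(CH3)= of the side chain and lies one CH2 away from the ring =CH of the C(CH2OH)=CH unit. With that =CH at carboxyl level, the CH is the β-carbon of an enoate, so the C–B bond can be set enantioselectively, and the same carbonyl later closes the ring.
4. Stereochemistry: the CH centre comes from the catalyst-controlled borylation and is carried over with retention in the boron-to-carbon 1,2-shift; the side-chain E alkene comes from the Z iodide by the geometry-inverting Zweifel sequence.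
5. Ring alkenes: the Z-methyl alkene comes from nerylacetone, the E-methyl alkene from syn carboalumination, and the hydroxymethyl alkene from the Z-selective ring-closing olefination.

Key step: step 11

Remark: isomerically pure (5Z)-nerylacetone is taken as the commercial starting material, and the Josiphos enantiomer in step 7 is the one that leads to the 3R boronate.

**Route**

Step 1
Reactants: 1 (5Z)-6,10-dimethylundeca-5,9-dien-2-one (nerylacetone)
Product: 3 (5Z)-6,10-dimethylundeca-5,9-dien-1-yne, via enol phosphate 2 (not isolated)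
Conditions: LDA (1.1 equiv), THF, −78 °C; ClP(O)(OEt)2, −78 °C → rt; LDA (2.3 equiv), −78 °C → rt
Reagents that add atoms: none
Why: Negishi methyl ketone → terminal alkyne conversion, in which the kinetic methyl-side enolate is O-phosphorylated and the enol phosphate undergoes base-induced elimination while the 5Z alkene is untouched.

Step 2
Reactants: 3 (5Z)-6,10-dimethylundeca-5,9-dien-1-yne
Product: 6 (3E,7Z)-4,8,12-trimethyltrideca-3,7,11-trien-1-ol, via alkenylalane 4 (not isolated), via lithium alanate 5 (not isolated)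
Conditions: Me3Al (2 equiv), Cp2ZrCl2 (0.25 equiv), CH2Cl2, rt; n-BuLi, THF, −78 °C; oxirane, −78 → 0 °C
Reagents that add atoms: trimethylaluminium, C[Al](C)C; oxirane, C1CO1
Why: zirconium-catalysed Negishi carboalumination adds CH3 and Al syn with Al at the terminal carbon, which fixes the E trisubstituted alkene, and the derived alkenylalanate should open oxirane with retention of geometry.

Step 3
Reactants: 6 (3E,7Z)-4,8,12-trimethyltrideca-3,7,11-trien-1-ol
Product: 7 (3E,7Z)-1-chloro-4,8,12-trimethyltrideca-3,7,11-triene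
Conditions: PPh3, NCS, THF, 0 °C → rt
Reagents that add atoms: N-chlorosuccinimide, O=C1CCC(=O)N1Cl
Why: Appel-type chlorination by SN2 displacement of the oxyphosphonium, giving a primary chloride that serves as an inert placeholder for the later iodide.

Step 4
Reactants: 7 (3E,7Z)-1-chloro-4,8,12-trimethyltrideca-3,7,11-triene
Product: 9 3-[(3Z,7E)-10-chloro-3,7-dimethyldeca-3,7-dien-1-yl]-2,2-dimethyloxirane, via bromohydrin 8 (not isolated)
Conditions: NBS (1.05 equiv), THF/H2O, 0 °C; K2CO3, MeOH, rt
Reagents that add atoms: water, O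
Why: terminal-selective bromohydrin formation of a polyprenyl chain in aqueous medium (the isopropylidene end is the most exposed alkene) followed by base-induced closure to the epoxide, whose stereocentre is irrelevant because it is destroyed in step 5.

Step 5
Reactants: 9 3-[(3Z,7E)-10-chloro-3,7-dimethyldeca-3,7-dien-1-yl]-2,2-dimethyloxirane
Product: 10 (4Z,8E)-11-chloro-4,8-dimethylundeca-4,8-dienal
Conditions: H5IO6, THF/Et2O, 0 °C
Reagents that add atoms: none
Why: periodic acid opens the epoxide and cleaves the resulting glycol (Malaprade-type cleavage) to the aldehyde and acetone without touching the trisubstituted alkenes.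

Step 6
Reactants: 10 (4Z,8E)-11-chloro-4,8-dimethylundeca-4,8-dienal
Product: 11 tert-butyl (2E,6Z,10E)-13-chloro-6,10-dimethyltrideca-2,6,10-trienoate
Conditions: t-BuO2CCH2P(O)(OEt)2, LiCl, DBU, MeCN, rt
Reagents that add atoms: tert-butyl 2-(diethoxyphosphoryl)acetate, CCOP(=O)(CC(=O)OC(C)(C)C)OCC
Why: Horner–Wadsworth–Emmons olefination under Masamune–Roush conditions should give the E enoate with a base mild enough for the enolisable aldehyde.

Step 7
Reactants: 11 tert-butyl (2E,6Z,10E)-13-chloro-6,10-dimethyltrideca-2,6,10-trienoate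
Product: 12 tert-butyl (3R,6Z,10E)-13-chloro-6,10-dimethyl-3-(4,4,5,5-tetramethyl-1,3,2-dioxaborolan-2-yl)trideca-6,10-dienoate
Conditions: B2pin2 (1.1 equiv), CuCl (3 mol%), NaOt-Bu (6 mol%), Josiphos (3 mol%), MeOH (2 equiv), THF, rt
Reagents that add atoms: bis(pinacolato)diboron, CC1(C)OB(OC1(C)C)B1OC(C)(C)C(C)(C)O1
Why: copper(I)-catalysed enantioselective conjugate borylation of an (E)-β-alkyl enoate, in which the chiral Cu–Bpin complex selects the enoate face and so sets the C–B stereocentre (3R), methanol protonates the copper enolate, and the catalytic amount of alkoxide leaves the alkyl chloride alone.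

Step 8
Reactants: 13 but-2-yn-1-ol
Product: 15 (2Z)-3-iodobut-2-en-1-ol, via cyclic vinylalanate 14 (not isolated)
Conditions: Red-Al, THF, 0 °C → rt; EtOAc; I2, −78 → 0 °C
Reagents that add atoms: iodine, II
Why: hydroxyl-directed trans-hydroalumination of the propargylic alcohol gives the cyclic vinylalanate, and iodinolysis with retention gives the Z iodide with iodine cis to CH2OH.

Step 9
Reactants: 15 (2Z)-3-iodobut-2-en-1-ol
Product: 16 (2Z)-1-bromo-3-iodobut-2-ene
Conditions: CBr4, PPh3, CH2Cl2, 0 °C
Reagents that add atoms: carbon tetrabromide, BrC(Br)(Br)Br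
Why: Appel bromination by SN2 at the primary allylic carbon, without allylic transposition or loss of alkene geometry.

Step 10
Reactants: 16 (2Z)-1-bromo-3-iodobut-2-ene
Product: 17 (2Z)-2-iodo-6-methylhepta-2,5-diene
Conditions: Me2C=CHMgBr, CuI (10 mol%), THF, −30 → 0 °C
Reagents that add atoms: (2-methylprop-1-en-1-yl)magnesium bromide, CC(C)=C[Mg]Br
Why: copper-catalysed allylic substitution by the alkenyl Grignard reagent at the primary carbon (the γ-carbon is fully substituted and bears iodine) should give the skipped diene, the vinylic C–I bond being inert under these conditions.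

Step 11
Reactants: 12 tert-butyl (3R,6Z,10E)-13-chloro-6,10-dimethyl-3-(4,4,5,5-tetramethyl-1,3,2-dioxaborolan-2-yl)trideca-6,10-dienoate; 17 (2Z)-2-iodo-6-methylhepta-2,5-diene
Product: 21 tert-butyl (3R,6Z,10E)-13-chloro-6,10-dimethyl-3-[(2E)-6-methylhepta-2,5-dien-2-yl]trideca-6,10-dienoate, via alkenyllithium 18 (not isolated), via boronate complex 19 (not isolated), via iodo boronic ester 20 (not isolated)
Conditions: 17 (1.3 equiv), t-BuLi (2.6 equiv), Et2O, −78 °C; 12, THF, −78 °C; I2 (1.3 equiv), MeOH, −78 °C; NaOMe (3 equiv), MeOH, −78 °C → rt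
Reagents that add atoms: none
Why: tert-Butyllithium exchanges the iodide of 17 with retention to give 18, which adds to the boron of 12 to form boronate complex 19; iodine then forms an iodonium ion on the B-alkenyl C=C, the secondary alkyl group shifts from boron to the adjacent alkenyl carbon anti to the C–I bond (1,2-metallate rearrangement) to give 20, and methoxide-induced anti elimination of boron and iodide releases 21. The reaction type is the Zweifel olefination of enantioenriched secondary pinacol boronic esters with alkenyllithium reagents, which is established for trisubstituted alkenes. No ring is closed in this step. No new stereocentre remains: the migrating carbon keeps its configuration, so the 3R C–B centre of 12 becomes the R-configured CH that joins chain and side chain, and the two transient centres of 20 are destroyed in the elimination. The anti-migration/anti-elimination sequence inverts the alkenyl geometry, so boron cis to the CH2 group (from the Z iodide) should give the E trisubstituted alkene. Chemoselectivity is needed between boron and the ester and among the alkenes: addition of 18 to the Lewis-acidic boron at −78 °C should outrun attack on the hindered tert-butyl ester, the primary chloride is inert, and iodine should react first with the electron-rich alkenylboronate and not with the neutral trisubstituted alkenes.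

Step 12
Reactants: 21 tert-butyl (3R,6Z,10E)-13-chloro-6,10-dimethyl-3-[(2E)-6-methylhepta-2,5-dien-2-yl]trideca-6,10-dienoate
Product: 22 (3R,6Z,10E)-13-chloro-6,10-dimethyl-3-[(2E)-6-methylhepta-2,5-dien-2-yl]trideca-6,10-dien-1-ol
Conditions: DIBAL-H (2.5 equiv), CH2Cl2, −78 → 0 °C; Rochelle salt
Reagents that add atoms: none
Why: DIBAL reduction of the ester to the primary alcohol, which leaves the chloride, the alkenes and the allylic stereocentre untouched.

Step 13
Reactants: 22 (3R,6Z,10E)-13-chloro-6,10-dimethyl-3-[(2E)-6-methylhepta-2,5-dien-2-yl]trideca-6,10-dien-1-ol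
Product: 24 methyl (5E,9Z,13R)-2-[bis(2,2,2-trifluoroethoxy)phosphoryl]-15-hydroxy-6,10-dimethyl-13-[(2E)-6-methylhepta-2,5-dien-2-yl]pentadeca-5,9-dienoate, via iodide 23 (not isolated)
Conditions: (CF3CH2O)2P(O)CH2CO2Me (3 equiv), NaH (2.8 equiv), NaI (1 equiv), DMF, 0 → 55 °C
Reagents that add atoms: methyl 2-[bis(2,2,2-trifluoroethoxy)phosphoryl]acetate, COC(=O)CP(=O)(OCC(F)(F)F)OCC(F)(F)F
Why: Finkelstein exchange to the iodide in situ followed by C-alkylation of the soft sodium phosphonoacetate, which is too weak a base to deprotonate the free alcohol; excess reagent should limit dialkylation, and the new centre next to phosphorus is a mixture that is lost in step 15.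

Step 14
Reactants: 24 methyl (5E,9Z,13R)-2-[bis(2,2,2-trifluoroethoxy)phosphoryl]-15-hydroxy-6,10-dimethyl-13-[(2E)-6-methylhepta-2,5-dien-2-yl]pentadeca-5,9-dienoate
Product: 25 methyl (5E,9Z,13R)-2-[bis(2,2,2-trifluoroethoxy)phosphoryl]-6,10-dimethyl-13-[(2E)-6-methylhepta-2,5-dien-2-yl]-15-oxopentadeca-5,9-dienoate
Conditions: Dess–Martin periodinane, NaHCO3, CH2Cl2, 0 °C → rt
Reagents that add atoms: none
Why: Dess–Martin oxidation of the primary alcohol to the aldehyde under buffered, non-basic conditions that should not trigger premature olefination.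

Step 15
Reactants: 25 methyl (5E,9Z,13R)-2-[bis(2,2,2-trifluoroethoxy)phosphoryl]-6,10-dimethyl-13-[(2E)-6-methylhepta-2,5-dien-2-yl]-15-oxopentadeca-5,9-dienoate
Product: 26 methyl (1(14)Z,4E,8Z,12R)-5,9-dimethyl-12-[(2E)-6-methylhepta-2,5-dien-2-yl]cyclotetradeca-1(14),4,8-triene-1-carboxylate
Conditions: KHMDS (1.1 equiv, slow addition), 18-crown-6 (5 equiv), THF, 1 mM, −78 → −40 °C
Reagents that add atoms: none
Why: intramolecular Still–Gennari (Z-selective Horner–Wadsworth–Emmons) olefination at high dilution closes the 14-membered ring, and the trifluoroethyl phosphonate with the crown-complexed potassium counter-ion should make elimination of the kinetic adduct fast, placing CO2Me cis to the ring CH2 that leads to the stereocentre.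

Step 16
Reactants: 26 methyl (1(14)Z,4E,8Z,12R)-5,9-dimethyl-12-[(2E)-6-methylhepta-2,5-dien-2-yl]cyclotetradeca-1(14),4,8-triene-1-carboxylate
Product: 27 [(1(14)Z,4E,8Z,12R)-5,9-dimethyl-12-[(2E)-6-methylhepta-2,5-dien-2-yl]cyclotetradeca-1(14),4,8-trien-1-yl]methanol (CNP0288338.1)
Conditions: DIBAL-H (2.5 equiv), CH2Cl2, −78 °C; Rochelle salt
Reagents that add atoms: none
Why: DIBAL 1,2-reduction of the α,β-unsaturated ester should give the allylic alcohol without touching the alkenes or the stereocentre.

**Compound list**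

1 | (5Z)-6,10-dimethylundeca-5,9-dien-2-one (nerylacetone) | CC(=O)CC/C=C(/C)CCC=C(C)C | starting material
2 | diethyl (5Z)-6,10-dimethylundeca-1,5,9-trien-2-yl phosphate (enol phosphate, not isolated) | C=C(OP(=O)(OCC)OCC)CC/C=C(/C)CCC=C(C)C | intermediate
3 | (5Z)-6,10-dimethylundeca-5,9-dien-1-yne | C#CCC/C=C(/C)CCC=C(C)C | intermediate
4 | dimethyl[(1E,5Z)-2,6,10-trimethylundeca-1,5,9-trien-1-yl]alumane (not isolated) | C[Al](C)/C=C(\C)CC/C=C(/C)CCC=C(C)C | intermediate
5 | lithium butyl(dimethyl)[(1E,5Z)-2,6,10-trimethylundeca-1,5,9-trien-1-yl]aluminate (not isolated) | [Li+].CCCC[Al-](C)(C)/C=C(\C)CC/C=C(/C)CCC=C(C)C | intermediate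
6 | (3E,7Z)-4,8,12-trimethyltrideca-3,7,11-trien-1-ol | OCC/C=C(\C)CC/C=C(/C)CCC=C(C)C | intermediate
7 | (3E,7Z)-1-chloro-4,8,12-trimethyltrideca-3,7,11-triene | ClCC/C=C(\C)CC/C=C(/C)CCC=C(C)C | intermediate
8 | (6Z,10E)-3-bromo-13-chloro-2,6,10-trimethyltrideca-6,10-dien-2-ol (racemic bromohydrin, not isolated) | ClCC/C=C(\C)CC/C=C(/C)CCC(Br)C(C)(C)O | intermediate
9 | 3-[(3Z,7E)-10-chloro-3,7-dimethyldeca-3,7-dien-1-yl]-2,2-dimethyloxirane (racemic) | ClCC/C=C(\C)CC/C=C(/C)CCC1OC1(C)C | intermediate
10 | (4Z,8E)-11-chloro-4,8-dimethylundeca-4,8-dienal | ClCC/C=C(\C)CC/C=C(/C)CCC=O | intermediate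
11 | tert-butyl (2E,6Z,10E)-13-chloro-6,10-dimethyltrideca-2,6,10-trienoate | ClCC/C=C(\C)CC/C=C(/C)CC/C=C/C(=O)OC(C)(C)C | intermediate
12 | tert-butyl (3R,6Z,10E)-13-chloro-6,10-dimethyl-3-(4,4,5,5-tetramethyl-1,3,2-dioxaborolan-2-yl)trideca-6,10-dienoate | B1(OC(C)(C)C(C)(C)O1)[C@H](CC/C(C)=C\CC/C(C)=C/CCCl)CC(=O)OC(C)(C)C | intermediate
13 | but-2-yn-1-ol | CC#CCO | starting material
14 | sodium 2,2-bis(2-methoxyethoxy)-3-methyl-2,5-dihydro-1,2-oxaaluminol-2-uide (cyclic vinylalanate, Al cis to CH2O, not isolated) | CC1=CCO[Al-]1(OCCOC)OCCOC.[Na+] | intermediate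
15 | (2Z)-3-iodobut-2-en-1-ol | C/C(I)=C/CO | intermediate
16 | (2Z)-1-bromo-3-iodobut-2-ene | C/C(I)=C/CBr | intermediate
17 | (2Z)-2-iodo-6-methylhepta-2,5-diene | C/C(I)=C/CC=C(C)C | intermediate
18 | (6-methylhepta-2,5-dien-2-yl)lithium, Li cis to the CH2 chain (formally 2E because Li ranks below CH3; not isolated) | C/C([Li])=C/CC=C(C)C | intermediate
19 | lithium boronate complex of 12 and 18 (boron cis to the CH2 chain of the alkenyl group; not isolated) | CC(C)=CC/C=C(/C)[B-]1(OC(C)(C)C(C)(C)O1)[C@H](CC/C(C)=C\CC/C(C)=C/CCCl)CC(=O)OC(C)(C)C.[Li+] | intermediate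
20 | β-iodo boronic ester from anti addition of the migrating carbon and iodine (one of the two diastereomers that differ in the face attacked by iodine is drawn; not isolated) | CC(C)=CC[C@@H](I)[C@@](C)(B1OC(C)(C)C(C)(C)O1)[C@H](CC/C(C)=C\CC/C(C)=C/CCCl)CC(=O)OC(C)(C)C | intermediate
21 | tert-butyl (3R,6Z,10E)-13-chloro-6,10-dimethyl-3-[(2E)-6-methylhepta-2,5-dien-2-yl]trideca-6,10-dienoate | CC(C)=CC/C=C(\C)[C@H](CC/C(C)=C\CC/C(C)=C/CCCl)CC(=O)OC(C)(C)C | intermediate
22 | (3R,6Z,10E)-13-chloro-6,10-dimethyl-3-[(2E)-6-methylhepta-2,5-dien-2-yl]trideca-6,10-dien-1-ol | CC(C)=CC/C=C(\C)[C@H](CC/C(C)=C\CC/C(C)=C/CCCl)CCO | intermediate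
23 | (3R,6Z,10E)-13-iodo-6,10-dimethyl-3-[(2E)-6-methylhepta-2,5-dien-2-yl]trideca-6,10-dien-1-ol (not isolated) | CC(C)=CC/C=C(\C)[C@H](CC/C(C)=C\CC/C(C)=C/CCI)CCO | intermediate
24 | methyl (5E,9Z,13R)-2-[bis(2,2,2-trifluoroethoxy)phosphoryl]-15-hydroxy-6,10-dimethyl-13-[(2E)-6-methylhepta-2,5-dien-2-yl]pentadeca-5,9-dienoate (mixture at C-2) | CC(C)=CC/C=C(\C)[C@H](CC/C(C)=C\CC/C(C)=C/CCC(C(=O)OC)P(=O)(OCC(F)(F)F)OCC(F)(F)F)CCO | intermediate
25 | methyl (5E,9Z,13R)-2-[bis(2,2,2-trifluoroethoxy)phosphoryl]-6,10-dimethyl-13-[(2E)-6-methylhepta-2,5-dien-2-yl]-15-oxopentadeca-5,9-dienoate (mixture at C-2) | CC(C)=CC/C=C(\C)[C@H](CC/C(C)=C\CC/C(C)=C/CCC(C(=O)OC)P(=O)(OCC(F)(F)F)OCC(F)(F)F)CC=O | intermediate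
26 | methyl (1(14)Z,4E,8Z,12R)-5,9-dimethyl-12-[(2E)-6-methylhepta-2,5-dien-2-yl]cyclotetradeca-1(14),4,8-triene-1-carboxylate (as 27 with CO2Me in place of CH2OH) | CC(C)=CC/C=C(\C)[C@H]1C/C=C(\C(=O)OC)CC/C=C(\C)CC/C=C(/C)CC1 | intermediate
27 | [(1(14)Z,4E,8Z,12R)-5,9-dimethyl-12-[(2E)-6-methylhepta-2,5-dien-2-yl]cyclotetradeca-1(14),4,8-trien-1-yl]methanol (CNP0288338.1) | CC(C)=CC/C=C(\C)[C@H]1C/C=C(\CO)CC/C=C(\C)CC/C=C(/C)CC1 | target

**Step count**

Total steps: 16. Longest linear sequence: 13 (steps 1–7 and 11–16); steps 8–10 make the side-chain fragment.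

**Steps most likely to fail, with fallbacks**

Step 15 (ring closure). Intermolecular olefination may compete with cyclisation and give oligomers, and the constraint of the forming ring may erode the Z selectivity of the elimination. The fallback closes the ring by alkylation and sets the alkene afterwards. It sets out from alcohol 22: Dess–Martin oxidation gives the chloro aldehyde F1; tin(II) chloride-catalysed Roskamp homologation with methyl diazoacetate gives the β-keto ester F2; intramolecular C-alkylation (NaI, Cs2CO3, MeCN, high dilution, heat) joins the ester α-carbon to the CH2 that carried chlorine and gives the macrocyclic β-keto ester F3; triflation under non-chelating conditions (Tf2O, aqueous Me4NOH, toluene) should give the E enol triflate F4, in which OTf is trans to CO2Me; palladium-catalysed formate reduction (Pd(OAc)2, PPh3, Bu3N, HCO2H, DMF) replaces OTf by H with retention and comes back to the route at 26.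

Step 11 (key step). The alkenyllithium may attack or deprotonate the ester instead of adding to boron, and iodination of the other alkenes or a partial syn elimination may erode the E geometry. The fallback forms the same bond by auxiliary-controlled conjugate addition. It sets out from aldehyde 10: Horner–Wadsworth–Emmons olefination with diethyl [2-(4-benzyl-2-oxo-1,3-oxazolidin-3-yl)-2-oxoethyl]phosphonate (the enantiomer that leads to the 3R series; LiCl, i-Pr2NEt, MeCN) gives the N-enoyl oxazolidinone F5. Because a cuprate transfers the alkenyl group with retention, the E iodide is needed: 1-propynylmagnesium bromide and prenyl bromide (CuCl cat., THF) give 6-methylhept-5-en-2-yne F6, and hydrozirconation with excess Cp2ZrHCl (equilibration to zirconium on the methyl-bearing carbon) followed by I2 gives (2E)-2-iodo-6-methylhepta-2,5-diene F7. Lithium–iodine exchange, MgBr2·OEt2 and CuBr·SMe2 (THF/Me2S, −78 → −20 °C) should add the alkenyl group to F5 from the face opposite the benzyl group of the chelated s-cis imide and give the 3R conjugate adduct F8; LiBH4/MeOH removes the auxiliary and comes back to the route at 22.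

Step 4 (terminal bromohydrin). Bromohydrin formation may also occur at the two internal trisubstituted alkenes, or twice on the same chain. The fallback replaces the oxidative cleavage and the olefination by metathesis. It sets out from triene 7: cross-metathesis with tert-butyl acrylate (second-generation Hoveyda–Grubbs catalyst, CH2Cl2, 40 °C) should exchange only the isopropylidene terminus, the internal trisubstituted alkenes being much less reactive, and comes back to the route directly at 11. This fallback makes no new compound (F0).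

Further compounds
F1 | step 15 | (3R,6Z,10E)-13-chloro-6,10-dimethyl-3-[(2E)-6-methylhepta-2,5-dien-2-yl]trideca-6,10-dienal | CC(C)=CC/C=C(\C)[C@H](CC/C(C)=C\CC/C(C)=C/CCCl)CC=O
F2 | step 15 | methyl (5R,8Z,12E)-15-chloro-8,12-dimethyl-5-[(2E)-6-methylhepta-2,5-dien-2-yl]-3-oxopentadeca-8,12-dienoate | CC(C)=CC/C=C(\C)[C@H](CC/C(C)=C\CC/C(C)=C/CCCl)CC(=O)CC(=O)OC
F3 | step 15 | macrocyclic β-keto ester: as 26 but with C(=O)–CH(CO2Me) in place of CH=C(CO2Me) (mixture at the ester-bearing carbon) | CC(C)=CC/C=C(\C)[C@H]1CC(=O)C(C(=O)OC)CC/C=C(\C)CC/C=C(/C)CC1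
F4 | step 15 | E enol triflate of F3 (OTf trans to CO2Me) | CC(C)=CC/C=C(\C)[C@H]1C/C(OS(=O)(=O)C(F)(F)F)=C(\C(=O)OC)CC/C=C(\C)CC/C=C(/C)CC1
F5 | step 11 | 4-benzyl-3-[(2E,6Z,10E)-13-chloro-6,10-dimethyltrideca-2,6,10-trienoyl]-1,3-oxazolidin-2-one (one enantiomer; auxiliary stereochemistry not shown here or in F8) | ClCC/C=C(\C)CC/C=C(/C)CC/C=C/C(=O)N1C(Cc2ccccc2)COC1=O
F6 | step 11 | 6-methylhept-5-en-2-yne | CC#CCC=C(C)C
F7 | step 11 | (2E)-2-iodo-6-methylhepta-2,5-diene | C/C(I)=C\CC=C(C)C
F8 | step 11 | 4-benzyl-3-{(3R,6Z,10E)-13-chloro-6,10-dimethyl-3-[(2E)-6-methylhepta-2,5-dien-2-yl]trideca-6,10-dienoyl}-1,3-oxazolidin-2-one | CC(C)=CC/C=C(\C)[C@H](CC/C(C)=C\CC/C(C)=C/CCCl)CC(=O)N1C(Cc2ccccc2)COC1=O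
F0 | step 4 | none | none
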